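Readings and results are simulated with constants of no real substance, and the scatter is random.

Two questions are put to this flask, and both turn on one ratio. An excess among the two substrates means left-handed over right-handed equal to one minus the excess, over one plus the excess. At 98% this **allowed ratio** is 1.01%. With the right-handed substrate near 49%, as in the theta run, the left-handed substrate must fall below 0.495% of the charge.

common to all: left-handed substrate 0.46 M; right-handed substrate 0.46 M; solid reagent 0.552 M

| charge | free catalyst | remark | time |
|---|---|---|---|
| epsilon | 0.23 mM | run made earlier |  |
| theta | 0.92 mM | run made earlier |  |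
| flask | 0.46 mM |  | 12 h |

| run | time / h | right-handed substrate / % | left-handed substrate / % |
|---|---|---|---|
| epsilon | 2.50 | 54 | 35 |
| epsilon | 5.00 | 48 | 21 |
| epsilon | 8.00 | 54 | 9 |
| epsilon | 10.0 | 47 | 7 |
| epsilon | 12.0 | 48 | 6 |
| epsilon | 15.0 | 53 | 0 |
| theta | 2.50 | 50 | 30 |
| theta | 5.00 | 47 | 11 |
| theta | 8.00 | 52 | 1 |
| theta | 10.0 | 49 | 0 |
| theta | 12.0 | 49 | 0 |
| theta | 15.0 | 47 | 1 |

(each reading ± 2 percentage points)

* whether the excess of right-handed substrate over left-handed substrate among what is left of the two reaches 98% by 12 h (yes / no)
* the highest excess of right-handed substrate over left-handed substrate among what is left of the two up to 12 h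

- free catalyst is single-handed; left-handed substrate and right-handed substrate are mirror images of each other, charged as a racemate, each of them at the stated concentration
- as a solid, counted per litre of solution: solid reagent
- at the start none of the solid reagent is in solution

Two chemists dispute the flask, whose charge of [free catalyst] is 0.46 mM. For this flask both take 5.00% of left-handed substrate at 8.00 h, the mean of the readings of the two runs, with their scatter.

The first trusts a first-order tail. In the epsilon run the left-handed substrate falls with a constant read as 0.179 h⁻¹, so twice the catalyst charged, in the flask, gives him 0.358 h⁻¹. That leaves 1.19% at 12 h, more than the limit, so the answer is no.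

The second sees the dissolving of the solid reagent as the rate-limiting step of the early loss. The theta run was charged with 4.00 times the catalyst of the epsilon run, yet its loss of left-handed substrate by the first reading is just 1.33 times as large, as far as the scatter lets one read. Her straight line from the charge through that mean point crosses the limit at 8.80 h, an estimate for the flask. She grants the first his tail on the epsilon run's late readings, from 21% to 6%. I side with her and say yes.

The forecast differs from my reckoning: no, with a top of 97% (range 93% to 99.5%), “giving a first-order tail”.

The flask gives yes, with a top of 99.2%.

    free catalyst + left-handed substrate ⇌ catalyst intermediate A (K = 5.38 L mol⁻¹, k = 1890 L mol⁻¹ min⁻¹)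
    free catalyst + right-handed substrate ⇌ catalyst intermediate B (K = 0.750 L mol⁻¹, k = 144 L mol⁻¹ min⁻¹)
    partner + catalyst intermediate A → free catalyst + left-handed product (k = 200 L mol⁻¹ min⁻¹)
    partner + catalyst intermediate B → free catalyst + right-handed product (k = 8.75 L mol⁻¹ min⁻¹)
    solid reagent ⇌ partner, rate k5*(cs5 - [partner]) while solid is left; crystals form when [partner] > cs5 (solubility = 0.220 M, k = 0.00637 min⁻¹)
    left-handed product ⇌ right-handed product (k = 0.00892 min⁻¹)
    free catalyst ⇌ dormant form (K = 3.50, k = 0.00609 min⁻¹)

The excess reaches 98% at 10.4 h, 1.60 h after her line. At 12.0 h this flask holds 0.203% of left-handed substrate against 48.3% of right-handed, a ratio of 0.420%, less than the allowed ratio. With half the right-handed substrate and all other amounts as they are, the end excess is 98.8%, which puts that flask below the allowed ratio too, at a ratio of 0.584%.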